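**Plan**
- **Feature:** each γ-butyrolactone ring (O1, C2=O, C3, C4, C5H2) has a C3–C4 bond joining two adjacent trans stereocentres. C3 carries a benzylic CH2 of the diaryl ether core. C4 carries the 3,4-dimethoxybenzyl group and C5H2–O1. With O1–C2 opened and C5 read as the stump of a propenyl group, each ring is a 2,3-disubstituted hex-4-enoic acid, the retron of an ester-enolate [3,3] shift.
- **Cuts, in order:** the phenol O–benzyl bond; both O1–C2 bonds; both C5=C bonds; both C3–C4 bonds at once; both ester C–O bonds; the two side-chain C–C bonds of the core; the diaryl ether C–O bond.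
- **Forward:** the arm alcohol (2 steps) and the core diacid (3 steps) are joined by double esterification. The double rearrangement then makes both C3–C4 bonds without closing a ring. Both lactone rings close together after alkene cleavage and reduction, and hydrogenolysis ends the route.
- **Stereochemistry:** the only chiral source is (S)-but-3-yn-2-ol. Trans-hydroalumination fixes the E alkene, the suprafacial chair shift moves the carbinol configuration to C4, and the Z ketene acetal sets C3. The thermodynamic trans preference of the lactone backs up C3.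

Key step: step 7

Remark: the four stereocentres of the SMILES are read as 3S,4S in both lactone rings (both trans), and the route is built for this enantiomer.

**Step 1**
Reactants: 1 (S)-but-3-yn-2-ol; 2 3,4-dimethoxybenzyl bromide
Product: 3 (S)-5-(3,4-dimethoxyphenyl)pent-3-yn-2-ol
Conditions: 1, EtMgBr (2.1 equiv), THF, 0 °C → rt; CuBr·SMe2 (10 mol %), then 2, THF, 50 °C; aq NH4Cl
Reagents that add atoms: none
Why: Copper-catalysed alkylation of an alkynylmagnesium bromide with a benzylic bromide forms the C–C bond at the alkyne terminus, because the magnesium alkoxide is a poor O-nucleophile, and the carbinol centre is not involved.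

**Step 2**
Reactants: 3 (S)-5-(3,4-dimethoxyphenyl)pent-3-yn-2-ol
Product: 4 (2S,3E)-5-(3,4-dimethoxyphenyl)pent-3-en-2-ol
Conditions: Red-Al (2.5 equiv), THF, 0 °C → rt; aq Rochelle salt
Reagents that add atoms: none
Why: Hydroxyl-directed trans-hydroalumination of a propargylic alcohol followed by protonolysis of the vinyl alanate should give only the E alkene, with the S carbinol centre retained.

**Step 3**
Reactants: 5 5-bromovanillin
Product: 6 4-(benzyloxy)-3-bromo-5-methoxybenzaldehyde
Conditions: BnBr, K2CO3, DMF, 50 °C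
Reagents that add atoms: benzyl bromide, BrCc1ccccc1
Why: Williamson ether synthesis on the acidic para-formyl phenol masks the one OH that must reappear in the target, as an ether that is inert to every later reagent up to the final hydrogenolysis.

**Step 4**
Reactants: 6 4-(benzyloxy)-3-bromo-5-methoxybenzaldehyde; 7 vanillin
Product: 8 4-(benzyloxy)-3-(4-formyl-2-methoxyphenoxy)-5-methoxybenzaldehyde
Conditions: CuI (20 mol %), picolinic acid (40 mol %), K3PO4, DMSO, 90 °C
Reagents that add atoms: none
Why: In this ligand-accelerated Ullmann diaryl ether coupling the copper(I) phenoxide of vanillin replaces the bromide, the picolinate ligand is the one suited to ortho-substituted partners, and the two non-enolisable aldehydes tolerate K3PO4.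

**Step 5**
Reactants: 8 4-(benzyloxy)-3-(4-formyl-2-methoxyphenoxy)-5-methoxybenzaldehyde
Product: 11 3-{4-(benzyloxy)-3-[4-(2-carboxyethyl)-2-methoxyphenoxy]-5-methoxyphenyl}propanoic acid (core diacid), via bis(arylidene) Meldrum adduct 9 (not isolated), via bis(benzyl) Meldrum adduct 10 (not isolated)
Conditions: Meldrum's acid (2.2 equiv), HCO2H–Et3N (5:2), 95–100 °C; dil HCl
Reagents that add atoms: Meldrum's acid, CC1(C)OC(=O)CC(=O)O1
Why: In this reductive Knoevenagel sequence each aldehyde condenses to a strongly electrophilic arylidene that takes hydride from formate, and the saturated adduct then hydrolyses and decarboxylates in the hot medium, with no metal or hydrogen present that could cleave the benzyl ether.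

**Step 6**
Reactants: 11 core diacid; 4 (2S,3E)-5-(3,4-dimethoxyphenyl)pent-3-en-2-ol (2.2 equiv)
Product: 12 bis[(2S,3E)-5-(3,4-dimethoxyphenyl)pent-3-en-2-yl] ester of core diacid 11
Conditions: EDC·HCl (2.6 equiv), DMAP (0.4 equiv), CH2Cl2, 0 °C → rt
Reagents that add atoms: none
Why: Steglich esterification activates the acid and not the alcohol, so both carbinol C–O bonds stay intact and the S configuration and E geometry of 4 pass unchanged into both arms.

**Step 7**
Reactants: 12 bis[(2S,3E)-5-(3,4-dimethoxyphenyl)pent-3-en-2-yl] ester of core diacid 11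
Product: 15 bis[(2S,3R,4E)-3-(3,4-dimethoxybenzyl)hex-4-enoic acid] whose two C2 atoms carry the two benzylic CH2 groups of the O-benzyl diaryl ether core, via (Z,Z)-bis(TBS ketene acetal) 13 (not isolated), via bis(TBS ester) 14 (not isolated)
Conditions: LDA (2.5 equiv), THF–DMPU (55:45), −78 °C; TBSCl (3 equiv), −78 °C → rt, then 50 °C; AcOH–THF–H2O, rt
Reagents that add atoms: TBSCl, CC(C)(C)[Si](C)(C)Cl (its silyl groups are present in 13 and 14 only and are lost before 15)
Why: LDA in THF–DMPU deprotonates both propanoate arms through an open transition state so that each enolate has its ArCH2 group cis to O–Li, O-silylation fixes this as the (Z,Z)-bis(silyl ketene acetal) 13, and on warming each arm undergoes a concerted suprafacial [3,3] shift that joins the ketene acetal carbon (future lactone C3) to the alkene terminus bearing the 3,4-dimethoxybenzyl group (future lactone C4) and leaves silyl ester 14, which mild acid hydrolyses to 15. The reaction type is the Ireland–Claisen rearrangement of a secondary (E)-allylic ester with 1,3-chirality transfer, run here on two independent arms of one molecule; no ring is closed, since the six-membered array exists only in the transition state. Each C3 of the hexenoic acid (R here, S once the propenyl group has become C5H2–O1) is controlled by the S carbinol centre and the E alkene: in the chair with the carbinol methyl pseudo-equatorial, the C–C bond forms on the face from which the C–O bond departs, and the new alkene is E. Each C2 (S) is controlled by the ketene acetal geometry, because the Z isomer places ArCH2 pseudo-equatorial and so gives the 2,3-syn acid, the one that maps onto the trans lactone. The step needs ester α-deprotonation rather than attack on the allylic-benzylic ArCH2–CH= protons (secured by the large pKa gap at −78 °C), O- rather than C-silylation (secured by TBSCl in the dipolar medium) and chair rather than boat (usual for acyclic E-allylic esters; a boat would invert only C2, which step 8 repairs). Because both arms carry the same stereochemical information, a rare mis-transfer in one arm gives a separable diastereomer and not the enantiomer, so the enantiomeric purity of 15 should exceed that of 1.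

**Step 8**
Reactants: 15 bis[(2S,3R,4E)-3-(3,4-dimethoxybenzyl)hex-4-enoic acid] on the O-benzyl diaryl ether core
Product: 18 O-benzyl bis-lactone with 3S,4S configuration in both rings, via dialdehyde diacid 16 (not isolated), via bis(hydroxy acid) 17 (not isolated)
Conditions: O3, CH2Cl2–MeOH (4:1), Sudan Red 7B, −78 °C; NaBH4 (excess), −78 → 0 °C; 1 M HCl to pH 2, then TsOH (cat), CH2Cl2, rt; crude product with DBU (0.2 equiv), CH2Cl2, rt
Reagents that add atoms: ozone, [O-][O+]=O
Why: Criegee ozonolysis of the two 1,2-disubstituted alkenes should outrun attack on the arenes at −78 °C with a dye end point, in-flask borohydride reduction takes the aldehyde stage to the primary alcohols before the formyl-bearing carbon can enolise, acid closes both five-membered lactones by O-acylation, and DBU, which can reach only the lactone C3–H, converts any cis ring to the more stable trans ring.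

**Step 9**
Reactants: 18 O-benzyl bis-lactone
Product: 19 CNP0183104.1, (3S,4S)-4-(3,4-dimethoxybenzyl)-3-[4-(5-{[(3S,4S)-4-(3,4-dimethoxybenzyl)-2-oxotetrahydrofuran-3-yl]methyl}-2-hydroxy-3-methoxyphenoxy)-3-methoxybenzyl]dihydrofuran-2(3H)-one
Conditions: H2 (1 atm), 10% Pd/C, EtOAc–EtOH, rt
Reagents that add atoms: none
Why: Catalytic hydrogenolysis cleaves only the O–CH2Ph bond, since the diaryl ether, the methyl ethers and the non-benzylic lactone C5–O1 bonds are inert and no stereocentre is touched.

**Compound list**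
1 | (S)-but-3-yn-2-ol | C[C@H](O)C#C | starting material
2 | 3,4-dimethoxybenzyl bromide | COc1ccc(CBr)cc1OC | starting material
3 | (S)-5-(3,4-dimethoxyphenyl)pent-3-yn-2-ol | COc1ccc(CC#C[C@H](C)O)cc1OC | intermediate
4 | (2S,3E)-5-(3,4-dimethoxyphenyl)pent-3-en-2-ol | COc1ccc(C/C=C/[C@H](C)O)cc1OC | intermediate
5 | 5-bromovanillin | COc1cc(C=O)cc(Br)c1O | starting material
6 | 4-(benzyloxy)-3-bromo-5-methoxybenzaldehyde | COc1cc(C=O)cc(Br)c1OCc1ccccc1 | intermediate
7 | vanillin | COc1cc(C=O)ccc1O | starting material
8 | 4-(benzyloxy)-3-(4-formyl-2-methoxyphenoxy)-5-methoxybenzaldehyde | COc1cc(C=O)ccc1Oc1cc(C=O)cc(OC)c1OCc1ccccc1 | intermediate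
9 | bis(arylidene) Meldrum adduct (each CHO of 8 turned into CH=C5 of a 2,2-dimethyl-1,3-dioxane-4,6-dione) | COc1cc(C=C2C(=O)OC(C)(C)OC2=O)ccc1Oc1cc(C=C2C(=O)OC(C)(C)OC2=O)cc(OC)c1OCc1ccccc1 | intermediate (not isolated)
10 | bis(benzyl) Meldrum adduct (both C=C bonds of 9 reduced) | COc1cc(CC2C(=O)OC(C)(C)OC2=O)ccc1Oc1cc(CC2C(=O)OC(C)(C)OC2=O)cc(OC)c1OCc1ccccc1 | intermediate (not isolated)
11 | 3-{4-(benzyloxy)-3-[4-(2-carboxyethyl)-2-methoxyphenoxy]-5-methoxyphenyl}propanoic acid | COc1cc(CCC(=O)O)ccc1Oc1cc(CCC(=O)O)cc(OC)c1OCc1ccccc1 | intermediate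
12 | bis[(2S,3E)-5-(3,4-dimethoxyphenyl)pent-3-en-2-yl] ester of 11 | COc1ccc(C/C=C/[C@H](C)OC(=O)CCc2ccc(Oc3cc(CCC(=O)O[C@@H](C)/C=C/Cc4ccc(OC)c(OC)c4)cc(OC)c3OCc3ccccc3)c(OC)c2)cc1OC | intermediate
13 | (Z,Z)-bis(tert-butyldimethylsilyl ketene acetal) of 12 (ArCH2 cis to OSi in both arms) | COc1ccc(C/C=C/[C@H](C)O/C(O[Si](C)(C)C(C)(C)C)=C/Cc2ccc(Oc3cc(C/C=C(O[Si](C)(C)C(C)(C)C)/O[C@@H](C)/C=C/Cc4ccc(OC)c(OC)c4)cc(OC)c3OCc3ccccc3)c(OC)c2)cc1OC | intermediate (not isolated)
14 | bis(tert-butyldimethylsilyl ester) of 15 | COc1ccc(C[C@H](/C=C/C)[C@@H](C(=O)O[Si](C)(C)C(C)(C)C)Cc2ccc(Oc3cc(C[C@H](C(=O)O[Si](C)(C)C(C)(C)C)[C@@H](/C=C/C)Cc4ccc(OC)c(OC)c4)cc(OC)c3OCc3ccccc3)c(OC)c2)cc1OC | intermediate (not isolated)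
15 | bis[(2S,3R,4E)-3-(3,4-dimethoxybenzyl)hex-4-enoic acid] linked through C2–CH2 to the O-benzyl diaryl ether core | COc1ccc(C[C@H](/C=C/C)[C@@H](C(=O)O)Cc2ccc(Oc3cc(C[C@H](C(=O)O)[C@@H](/C=C/C)Cc4ccc(OC)c(OC)c4)cc(OC)c3OCc3ccccc3)c(OC)c2)cc1OC | intermediate
16 | dialdehyde diacid, both arms (2S,3S)-3-(3,4-dimethoxybenzyl)-4-oxobutanoic acid (free or as pseudo-acid lactol) | COc1ccc(C[C@H](C=O)[C@@H](C(=O)O)Cc2ccc(Oc3cc(C[C@H](C(=O)O)[C@@H](C=O)Cc4ccc(OC)c(OC)c4)cc(OC)c3OCc3ccccc3)c(OC)c2)cc1OC | intermediate (not isolated)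
17 | bis(hydroxy acid), both arms (2S,3S)-3-(3,4-dimethoxybenzyl)-4-hydroxybutanoic acid | COc1ccc(C[C@H](CO)[C@@H](C(=O)O)Cc2ccc(Oc3cc(C[C@H](C(=O)O)[C@@H](CO)Cc4ccc(OC)c(OC)c4)cc(OC)c3OCc3ccccc3)c(OC)c2)cc1OC | intermediate (not isolated)
18 | O-benzyl bis-lactone, 3S,4S in both rings | COc1ccc(C[C@@H]2COC(=O)[C@H]2Cc2ccc(Oc3cc(C[C@@H]4C(=O)OC[C@H]4Cc4ccc(OC)c(OC)c4)cc(OC)c3OCc3ccccc3)c(OC)c2)cc1OC | intermediate
19 | CNP0183104.1 | COc1ccc(C[C@@H]2COC(=O)[C@H]2Cc2ccc(Oc3cc(C[C@@H]4C(=O)OC[C@H]4Cc4ccc(OC)c(OC)c4)cc(OC)c3O)c(OC)c2)cc1OC | target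

**Step count**
- Total: 9 steps.
- Longest linear sequence: 7 steps (steps 3, 4, 5, 6, 7, 8, 9, from 5-bromovanillin).

**Steps most likely to fail**

**Step 7.** Both arms must be enolised, O-silylated and rearranged in one flask, so any shortfall per arm counts twice. Incomplete double silylation, loss of ketene acetal geometry, ketene-type fragmentation of the enolate on warming, or proton abstraction at the allylic-benzylic CH2 would each lead to mixtures.

The fallback keeps the [3,3] chirality transfer for C4 but makes the C3 substituent bond by alkylation. It sets out from 4 and 8 and comes back at 18.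
- A Johnson orthoester Claisen rearrangement of 4 (MeC(OEt)3, cat propionic acid, 135 °C) should give ethyl (3S,4E)-3-(3,4-dimethoxybenzyl)hex-4-enoate F1 in the same suprafacial sense.
- Ozonolysis of F1 with borohydride work-up gives ethyl (3S)-4-(3,4-dimethoxyphenyl)-3-(hydroxymethyl)butanoate F2.
- TsOH closes F2 to (4S)-4-(3,4-dimethoxybenzyl)dihydrofuran-2(3H)-one F3.
- In parallel, NaBH4 reduces 8 to [4-(benzyloxy)-3-(4-(hydroxymethyl)-2-methoxyphenoxy)-5-methoxyphenyl]methanol F4.
- PBr3 converts F4 to 2-(benzyloxy)-5-(bromomethyl)-1-[4-(bromomethyl)-2-methoxyphenoxy]-3-methoxybenzene F5.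
- The lithium enolate of F3 (LiHMDS, THF, −78 °C, 2.2 equiv) is alkylated at both ends of F5, anti to the C4 substituent. This is the standard trans-selective entry to dibenzylbutyrolactones and gives 18.

**Step 4.** The phenoxide of vanillin is deactivated by its para formyl group, and the bromide sits next to a benzyloxy group. The C–O coupling may therefore be slow and lose out to protodebromination or catalyst decay.

The fallback reverses the roles of the two rings and uses addition–elimination in place of copper catalysis. It sets out from 6 and comes back at 8.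
- Miyaura borylation of 6 (B2pin2, Pd(dppf)Cl2, KOAc, dioxane, 90 °C) gives 4-(benzyloxy)-3-methoxy-5-(4,4,5,5-tetramethyl-1,3,2-dioxaborolan-2-yl)benzaldehyde F6.
- Sodium perborate (THF–H2O, rt) oxidises F6 to 4-(benzyloxy)-3-hydroxy-5-methoxybenzaldehyde F7.
- SNAr of F7 on commercial 4-fluoro-3-methoxybenzaldehyde (K2CO3, DMF, 110 °C), whose fluoride is activated by the para formyl group, gives 8.

**Step 8.** Ozone may also attack the four electron-rich rings or the benzylic C–H of the ether once the alkenes are consumed. A long-lived aldehyde stage could also enolise at the carbon that becomes lactone C4.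

The fallback replaces ozone by an alkene-specific osmium dihydroxylation and glycol cleavage. It sets out from 15 and comes back at 16.
- The bis(sodium carboxylate) of 15 (K2OsO4·2H2O cat, NMO, aq NaHCO3–acetone) gives the bis(4,5-dihydroxy) diacid F8 as a mixture at the new carbinol centres, which are destroyed in the next operation.
- NaIO4 in the same buffered medium cleaves both glycols to 16, held as its pseudo-acid lactol.
- 16 is reduced, lactonised and equilibrated as in step 8.

**Further compounds**
F1 | step 7 | ethyl (3S,4E)-3-(3,4-dimethoxybenzyl)hex-4-enoate | COc1ccc(C[C@H](/C=C/C)CC(=O)OCC)cc1OC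
F2 | step 7 | ethyl (3S)-4-(3,4-dimethoxyphenyl)-3-(hydroxymethyl)butanoate | COc1ccc(C[C@H](CO)CC(=O)OCC)cc1OC
F3 | step 7 | (4S)-4-(3,4-dimethoxybenzyl)dihydrofuran-2(3H)-one | COc1ccc(C[C@@H]2COC(=O)C2)cc1OC
F4 | step 7 | [4-(benzyloxy)-3-(4-(hydroxymethyl)-2-methoxyphenoxy)-5-methoxyphenyl]methanol | COc1cc(CO)ccc1Oc1cc(CO)cc(OC)c1OCc1ccccc1
F5 | step 7 | 2-(benzyloxy)-5-(bromomethyl)-1-[4-(bromomethyl)-2-methoxyphenoxy]-3-methoxybenzene | COc1cc(CBr)ccc1Oc1cc(CBr)cc(OC)c1OCc1ccccc1
F6 | step 4 | 4-(benzyloxy)-3-methoxy-5-(4,4,5,5-tetramethyl-1,3,2-dioxaborolan-2-yl)benzaldehyde | COc1cc(C=O)cc(B2OC(C)(C)C(C)(C)O2)c1OCc1ccccc1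
F7 | step 4 | 4-(benzyloxy)-3-hydroxy-5-methoxybenzaldehyde | COc1cc(C=O)cc(O)c1OCc1ccccc1
F8 | step 8 | bis(4,5-dihydroxy) diacid from 15 (2S,3S, new carbinol centres unassigned) | COc1ccc(C[C@H](C(O)C(C)O)[C@@H](C(=O)O)Cc2ccc(Oc3cc(C[C@H](C(=O)O)[C@@H](C(O)C(C)O)Cc4ccc(OC)c(OC)c4)cc(OC)c3OCc3ccccc3)c(OC)c2)cc1OC
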